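The data stem from a simulated flask for an exercise; the scatter is artificial.

A decade of c(partner) is our unit, and larch charges ten times the partner of oak.

| flask | substrate | partner | free catalyst | remark | time |
|---|---|---|---|---|---|
| spring | 2 M | 0.24 M | 2 mM | run made earlier |  |
| summer | 2 M | 2.7 M | 2 mM | run made earlier |  |
| oak | 2.0 M | 0.200 M | 2.0 mM |  | 3.0 min |
| alder | 2.0 M | 0.600 M | 2.0 mM |  | 3.0 min |
| larch | 2.0 M | 2.00 M | 2.0 mM |  | 3.0 min |

- spring (time / min: open intermediate / %, product / %, substrate / %): 0.250: 22, 1, 41; 0.500: 22, 0, 26; 1.33: 15, 2, 17; 3.00: 7, 7, 10
- summer (time / min: open intermediate / %, product / %, substrate / %): 0.417: 24, 4, 27; 1.00: 18, 6, 18; 2.00: 9, 11, 10; 3.00: 6, 14, 8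

(standard deviation of a reading: 2 percentage points)

- the earlier runs were read with a standard deviation of 2 percentage points
- "hardly changes" means that all values lie within two and a half points (for a concentration: within two and a half percent of the largest)

- [open intermediate] at the end for oak, alder, larch, in this order
- the shape of the row from first to last (hardly changes / falls all the way / falls, then rises / rises all the way / rises, then falls)

With little partner to spare, we must decide whether larch earns its charge. Spring and summer end at 7% and 6% of open intermediate, which gives a partner power of −0.0637: the change in the base-ten logarithm of c(open intermediate) at the end per decade of c(partner), an apparent order. The scatter of those two readings puts 0.182 on it, which is more than the size of the power, so even its sign stays open.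

Starting from spring's reading, we commit to 0.142 M, 0.132 M and 0.122 M for oak, alder and larch. That is a fall of 0.97 percentage points across the decade, less than the scatter of one reading. We still charge larch, since it gives the row its full decade, and we hold substrate and free catalyst as in oak. If partner runs short, alder is the flask we leave out.

The forecast gives 0.14 M, 0.13 M and 0.12 M, so the shape is falls all the way. In its words: “I expect a small monotonic decline, though this is uncertain given the 2-point reading error.”

The flasks end at 0.200 M, 0.187 M and 0.152 M, so the shape is falls all the way.

    free catalyst + open intermediate ⇌ catalyst intermediate (K = 0.500 M⁻¹, k = 14.0 M⁻¹ s⁻¹)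
    substrate + free catalyst ⇌ free catalyst + open intermediate (K = 0.830, k = 20.0 M⁻¹ s⁻¹)
    2 substrate → homo dimer (k = 0.0170 M⁻¹ s⁻¹)
    partner + catalyst intermediate → free catalyst + product (k = 3.00 M⁻¹ s⁻¹)

In oak, the homo dimer holds 77.7% of the substrate charged at the end. Carried from oak's end to alder, our power gives 0.186 M, and alder stands at 0.187 M.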